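(Chromane numbering: O1, C2, C3, C4, C4a, C5–C8, C8a.) After a MOM group is removed from O6, the dihydropyran ring is opened at C4–C4a. The chromane is an isomer of the open-chain aryl ether of (R)-geranyllinalool, and the forward closure is an imine-directed Rh(I) C–H hydroarylation of the vinyl group C3=C4.
Enabling feature: on the benzene ring, C4a lies between C5 (formyl group, a directing group as its imine) and C8a (carries O1 and so the tether). C4a–H is the only C–H ortho to C5 because C6 bears oxygen. C2 is fully substituted, so the vinyl group has no allylic hydrogen, cannot isomerise, and takes the metal at its terminal carbon C4.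
O1–C2 and the C2 stereocentre come from a Pd-catalysed decarboxylative asymmetric allylic etherification of an aryl (E,E,E)-geranylgeranyl carbonate.
That carbonate comes from 2,5-dihydroxy-4-methylbenzaldehyde (made from its dimethyl ether), geranylgeraniol and CDI. The OH hydrogen-bonded to CHO stays free and is then capped as a MOM ether.
Ring order: the benzene ring and the three E-olefins are bought; the dihydropyran ring is the only ring formed (step 5).

Key step: step 5

Assumption: with the (E)-allyl carbonate, the (R,R)-configured DACH-phenyl ligand is taken to give the (R)-ether. The sense of induction is to be verified on 7; if it is opposite, the (S,S)-ligand is used and nothing else changes.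

Step 1
Reactants: 1 2,5-dimethoxy-4-methylbenzaldehyde
Product: 2 2,5-dihydroxy-4-methylbenzaldehyde
Conditions: BBr3 (3.5 equiv), CH2Cl2, −78 °C to rt; H2O quench
Reagents that add atoms: none
Why: BBr3 cleavage of aryl methyl ethers cuts both O–CH3 bonds via aryloxydibromoboranes, while the formyl group is only complexed and returns on hydrolysis; no stereocentre is involved.

Step 2
Reactants: 3 (2E,6E,10E)-geranylgeraniol; 2 2,5-dihydroxy-4-methylbenzaldehyde
Product: 5 5-formyl-4-hydroxy-2-methylphenyl (2E,6E,10E)-geranylgeranyl carbonate, via geranylgeranyl imidazole-1-carboxylate 4 (not isolated)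
Conditions: CDI (1.0 equiv), THF, rt; then 2 (1.05 equiv), DBU (10 mol %), THF, rt to 40 °C, N2
Reagents that add atoms: 1,1'-carbonyldiimidazole, O=C(n1ccnc1)n1ccnc1
Why: In this CDI-mediated carbonate synthesis (acyl transfer), the primary allylic alcohol gives the alkoxycarbonylimidazole, which should acylate only the OH para to the chelated one, because the OH next to CHO is held in a six-membered hydrogen-bond chelate and the desired isomer is therefore favoured in both rate and stability.

Step 3
Reactants: 5 5-formyl-4-hydroxy-2-methylphenyl geranylgeranyl carbonate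
Product: 6 5-formyl-4-(methoxymethoxy)-2-methylphenyl (2E,6E,10E)-geranylgeranyl carbonate
Conditions: MOMCl (2 equiv), i-Pr2NEt (3 equiv), CH2Cl2, 0 °C to rt
Reagents that add atoms: chloromethyl methyl ether, COCCl
Why: Standard MOM protection (O-alkylation with an α-chloro ether under amine base) masks the phenol that would otherwise bind Rh as an N,O-salicylaldiminate chelate in step 5, and the non-nucleophilic base leaves the aryl carbonate intact.

Step 4
Reactants: 6 5-formyl-4-(methoxymethoxy)-2-methylphenyl geranylgeranyl carbonate
Product: 7 2-(methoxymethoxy)-4-methyl-5-{[(3R,6E,10E)-3,7,11,15-tetramethylhexadeca-1,6,10,14-tetraen-3-yl]oxy}benzaldehyde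
Conditions: Pd2(dba)3·CHCl3 (2 mol %), (1R,2R)-N,N'-bis[2-(diphenylphosphino)benzoyl]cyclohexane-1,2-diamine (6 mol %), CH2Cl2 (0.05 M), 0 °C to rt, stopped at full conversion
Reagents that add atoms: none
Why: In this decarboxylative Tsuji–Trost asymmetric allylic etherification, Pd(0) ionises the (E)-trisubstituted allyl carbonate, loss of CO2 frees the aryloxide as the only nucleophile present, and its attack at the more substituted allyl terminus inside the chiral ligand pocket should give the branched tertiary ether and set C2 as (R) through discrimination of the enantiotopic olefin faces at ionisation.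

Step 5
Reactants: 7 2-(methoxymethoxy)-4-methyl-5-[(R)-geranyllinalyloxy]benzaldehyde
Product: 10 (2R)-6-(methoxymethoxy)-2,8-dimethyl-2-[(3E,7E)-4,8,12-trimethyltrideca-3,7,11-trien-1-yl]chromane-5-carbaldehyde, via open-chain N-benzyl aldimine 8 (not isolated), via cyclised N-benzyl aldimine 9 (not isolated)
Conditions: BnNH2 (1.0 equiv), 4 Å MS, PhMe, rt; then [RhCl(coe)2]2 (10 mol %), FcPCy2 (30 mol %), PhMe, 75 °C, Ar; then 10 % aq citric acid, THF, rt
Reagents that add atoms: water, O (aldehyde oxygen of 10); benzylamine, NCc1ccccc1 (its atoms stay only in 8 and 9)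
Why: The imine nitrogen binds Rh(I) and delivers it into C4a–H, the only C–H ortho to the imine carbon (C6 bears OMOM), to give a five-membered aza-rhodacycle hydride; the tethered vinyl group then coordinates and inserts into Rh–H with Rh going to terminal C4, and C–C reductive elimination from the seven-membered rhodacycle forms C4–C4a. The closest known reaction type is the Murai-type, imine-directed Rh(I) annulation of aromatic ketimines and aldimines that carry an alkene tethered at the meta position, which closes indanes, tetralins and dihydrobenzofurans at this same kind of doubly flanked C–H bond. The one ring that closes, the dihydropyran ring O1–C2–C3–C4–C4a–C8a, closes in a formal 6-endo-trig (anti-Markovnikov) hydroarylation, helped by the Thorpe–Ingold effect of the gem-disubstituted C2. No stereocentre is created, and C2 stays (R) because none of its four bonds is touched, whereas the thermal alternative (aromatic Claisen rearrangement) would break O1–C2. Six- over five-membered ring closure is secured by the fully substituted C2 next to C3, which makes the vinyl group a neohexene-type olefin that takes the metal at its CH2 end and cannot drift to an enol ether; chemoselectivity is secured because Rh–H insertion into the three trisubstituted chain olefins should be far slower than into the chelate-held monosubstituted one. The electron-rich ferrocenyl dialkylphosphine allows 75 °C, below the range in which α,α-disubstituted allyl aryl ethers rearrange, and the mildly acidic work-up returns the aldehyde with the MOM ether kept.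

Step 6
Reactants: 10 (2R)-6-(methoxymethoxy)chromane-5-carbaldehyde (MOM ether of the target)
Product: 11 (2R)-6-hydroxy-2,8-dimethyl-2-[(3E,7E)-4,8,12-trimethyltrideca-3,7,11-trien-1-yl]chromane-5-carbaldehyde (target)
Conditions: 3 M aq HCl/THF (1:4), 40 °C
Reagents that add atoms: none
Why: This is an acid-catalysed acetal hydrolysis; a MOM ether ortho to a formyl group is among the most labile aryl MOM ethers, so dilute acid at mild temperature should free the hydrogen-bonded phenol without touching the trisubstituted olefins, the chromane ether or C2.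

Compound list
1 | 2,5-dimethoxy-4-methylbenzaldehyde | COc1cc(C=O)c(OC)cc1C | starting material
2 | 2,5-dihydroxy-4-methylbenzaldehyde | Oc1cc(C=O)c(O)cc1C | intermediate
3 | (2E,6E,10E)-geranylgeraniol | CC(C)=CCC/C(C)=C/CC/C(C)=C/CC/C(C)=C/CO | starting material
4 | (2E,6E,10E)-geranylgeranyl 1H-imidazole-1-carboxylate | CC(C)=CCC/C(C)=C/CC/C(C)=C/CC/C(C)=C/COC(=O)n1ccnc1 | intermediate
5 | 5-formyl-4-hydroxy-2-methylphenyl (2E,6E,10E)-geranylgeranyl carbonate | CC(C)=CCC/C(C)=C/CC/C(C)=C/CC/C(C)=C/COC(=O)Oc1cc(C=O)c(O)cc1C | intermediate
6 | 5-formyl-4-(methoxymethoxy)-2-methylphenyl (2E,6E,10E)-geranylgeranyl carbonate | CC(C)=CCC/C(C)=C/CC/C(C)=C/CC/C(C)=C/COC(=O)Oc1cc(C=O)c(OCOC)cc1C | intermediate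
7 | 2-(methoxymethoxy)-4-methyl-5-{[(3R,6E,10E)-3,7,11,15-tetramethylhexadeca-1,6,10,14-tetraen-3-yl]oxy}benzaldehyde | CC(C)=CCC/C(C)=C/CC/C(C)=C/CC[C@](C)(C=C)Oc1cc(C=O)c(OCOC)cc1C | intermediate
8 | (E)-N-benzyl aldimine of 7 | CC(C)=CCC/C(C)=C/CC/C(C)=C/CC[C@](C)(C=C)Oc1cc(/C=N/Cc2ccccc2)c(OCOC)cc1C | intermediate
9 | (E)-N-benzyl aldimine of 10 | CC(C)=CCC/C(C)=C/CC/C(C)=C/CC[C@]1(C)CCc2c(/C=N/Cc3ccccc3)c(OCOC)cc(C)c2O1 | intermediate
10 | (2R)-6-(methoxymethoxy)-2,8-dimethyl-2-[(3E,7E)-4,8,12-trimethyltrideca-3,7,11-trien-1-yl]chromane-5-carbaldehyde | CC(C)=CCC/C(C)=C/CC/C(C)=C/CC[C@]1(C)CCc2c(C=O)c(OCOC)cc(C)c2O1 | intermediate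
11 | (2R)-6-hydroxy-2,8-dimethyl-2-[(3E,7E)-4,8,12-trimethyltrideca-3,7,11-trien-1-yl]chromane-5-carbaldehyde | CC(C)=CCC/C(C)=C/CC/C(C)=C/CC[C@]1(C)CCc2c(C=O)c(O)cc(C)c2O1 | target

Total step count: 6. Longest linear sequence: 6 steps (1 to 11; 5 steps from 3).

Steps most likely to fail

**Step 5 (key step).**
- What may go wrong: insertion of Rh into the crowded C4a–H bond may be too slow at 75 °C. At the higher temperatures then needed, three processes may take over: a [3,3] shift of the allyl aryl ether (loss of the O1–C2 bond and of the stereocentre), Markovnikov insertion followed by β-aryloxy elimination, or closure to the five-membered ring.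
- Fallback (sets out from 7, returns at 10): the same bond is closed in two stages by halogen-based cross-coupling instead of C–H activation. Compound 7 is protected in situ as its α-amino alkoxide with LiN(Me)CH2CH2NMe2, lithiated with n-BuLi at the position between the two directing groups, and quenched with I2 to give the iodo aldehyde F1. 9-BBN (2.3 equiv, THF, 0 °C to rt) hydroborates only the monosubstituted vinyl group and also reduces the aldehyde, giving the bis-boron adduct F2, which is used in the same flask. PdCl2(dppf) and aq K3PO4 in THF/DMF at 50 °C then close C4–C4a by intramolecular B-alkyl Suzuki–Miyaura coupling to give the chromanylmethanol F3. MnO2 in CH2Cl2 re-oxidises the benzylic alcohol to 10.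

**Step 4.**
- What may go wrong: the aryloxide may attack the primary allyl terminus; Pd(0) may re-ionise the tertiary ether, causing drift to the linear ether and erosion of enantiopurity; or the olefin faces may be insufficiently discriminated.
- Fallback (sets out from 6, returns at 7): the stereocentre is taken from a reagent-controlled epoxidation and an invertive substitution instead of a π-allyl complex. LiOH (THF/H2O, 0 °C) splits 6 into the free phenol F4 and recovered 3. Sharpless asymmetric epoxidation of 3 [Ti(Oi-Pr)4, L-(+)-diethyl tartrate, t-BuOOH, 4 Å MS, CH2Cl2, −20 °C] oxidises only the allylic-alcohol olefin and gives the (2S,3S)-epoxy alcohol F5. Ti(Oi-Pr)4-promoted, C3-selective opening of F5 by F4 with inversion gives the (2S,3R)-3-aryloxy-1,2-diol F6. 1,1'-Thiocarbonyldiimidazole gives the cyclic thionocarbonate F7. Corey–Winter olefination with 1,3-dimethyl-2-phenyl-1,3,2-diazaphospholidine at 40 °C turns the two diol carbons into the vinyl group of 7.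

**Step 2.**
- What may go wrong: acyl transfer to the chelated OH or to both OH groups, scrambling to the symmetric carbonates under DBU, or air oxidation of the hydroquinone under base.
- Fallback (sets out from 3 and 2, returns at 7): the aryl carbonate is given up and the ether is made intermolecularly. Compound 3 with ClCO2Me/pyridine gives the methyl carbonate F8. Intermolecular Pd-catalysed asymmetric allylic etherification of unprotected 2 with F8 (Pd/ligand system of step 4) relies on the low nucleophilicity of the chelated OH and gives the free-phenol tertiary ether F9. MOMCl/i-Pr2NEt converts F9 into 7.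

Further compounds
F1 | step 5 | 2-iodo-6-(methoxymethoxy)-4-methyl-3-{[(3R,6E,10E)-3,7,11,15-tetramethylhexadeca-1,6,10,14-tetraen-3-yl]oxy}benzaldehyde | CC(C)=CCC/C(C)=C/CC/C(C)=C/CC[C@](C)(C=C)Oc1c(I)c(C=O)c(OCOC)cc1C
F2 | step 5 | bis(9-BBN) adduct of F1 (B-alkyl at the former vinyl terminus, B-benzyloxy at the reduced formyl group) | CC(C)=CCC/C(C)=C/CC/C(C)=C/CC[C@](C)(CCB1C2CCCC1CCC2)Oc1c(I)c(COB2C3CCCC2CCC3)c(OCOC)cc1C
F3 | step 5 | {(2R)-6-(methoxymethoxy)-2,8-dimethyl-2-[(3E,7E)-4,8,12-trimethyltrideca-3,7,11-trien-1-yl]chroman-5-yl}methanol | CC(C)=CCC/C(C)=C/CC/C(C)=C/CC[C@]1(C)CCc2c(CO)c(OCOC)cc(C)c2O1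
F4 | step 4 | 5-hydroxy-2-(methoxymethoxy)-4-methylbenzaldehyde | Oc1cc(C=O)c(OCOC)cc1C
F5 | step 4 | (2S,3S)-2,3-epoxygeranylgeraniol | CC(C)=CCC/C(C)=C/CC/C(C)=C/CC[C@]1(C)O[C@H]1CO
F6 | step 4 | 5-{[(2S,3R,6E,10E)-1,2-dihydroxy-3,7,11,15-tetramethylhexadeca-6,10,14-trien-3-yl]oxy}-2-(methoxymethoxy)-4-methylbenzaldehyde | CC(C)=CCC/C(C)=C/CC/C(C)=C/CC[C@](C)([C@@H](O)CO)Oc1cc(C=O)c(OCOC)cc1C
F7 | step 4 | cyclic 1,2-thionocarbonate of F6 | CC(C)=CCC/C(C)=C/CC/C(C)=C/CC[C@](C)([C@@H]1COC(=S)O1)Oc1cc(C=O)c(OCOC)cc1C
F8 | step 2 | (2E,6E,10E)-geranylgeranyl methyl carbonate | CC(C)=CCC/C(C)=C/CC/C(C)=C/CC/C(C)=C/COC(=O)OC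
F9 | step 2 | 2-hydroxy-4-methyl-5-{[(3R,6E,10E)-3,7,11,15-tetramethylhexadeca-1,6,10,14-tetraen-3-yl]oxy}benzaldehyde | CC(C)=CCC/C(C)=C/CC/C(C)=C/CC[C@](C)(C=C)Oc1cc(C=O)c(O)cc1C
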